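## Retrosynthetic overview

1. The C9=C10 bond is made last by Julia–Kocienski olefination of PT-sulfone 19 with (2E,4E)-hepta-2,4-dienal 20; the saturated C1–C9 linker comes from a Wittig reaction on α-peroxy aldehyde 11 followed by diimide.
2. The aldehyde and acid arms of 11 are the two ends of a cleaved ring: lactone 9 arises by enzymatic Baeyer–Villiger desymmetrisation of meso ketone 8, which sets both quaternary peroxide carbons in one step (no peroxy-Michael closure, no peroxycarbenium/ketene-acetal addition).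
3. meso-8 comes from a [3+3] annulation of the acetylacetone/H2O2 bis-peroxyketal 3 with bis-allylsilane 5; the new carbon bridge can only be cis, which fixes the relative configuration.
4. Ring order: 1,2-dioxolane (step 1) → six-membered carbocycle across C3/C5, giving the 6,7-dioxabicyclo[3.2.1]octane (step 4) → ring-expanded seven-membered lactone (step 6) → opened again to leave only the dioxolane (step 7).

Assumption: simple reagents (H2O2, MeOH, Me3SiCl, O3, O2, LiOH, PPh3) are given by name and SMILES on the "Reagents that add atoms" line and carry no compound number.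
Assumption: Baeyer–Villiger monooxygenase panels contain enantiocomplementary enzymes; the one that delivers the lactone enantiomer drawn as 9 is used.
Assumption: the low-molecular-weight peroxides 2, 3, 7 and 8 are handled in solution on small scale.

## Route

Step 1
Reactants: 1 pentane-2,4-dione
Product: 2 3,5-dimethyl-1,2-dioxolane-3,5-diol (cis/trans mixture)
Conditions: 30% aq. H2O2 (1.05 equiv), 0 °C → rt
Reagents that add atoms: hydrogen peroxide, OO
Why: Double perhydration: H2O2 adds to one carbonyl and the hydroperoxide closes onto the second, giving the known cyclic bis(peroxyhemiketal); the 1,2-dioxolane ring and its O–O bond are made here, and the cis/trans ratio is irrelevant because both carbons are ionised later.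

Step 2
Reactants: 2 3,5-dimethyl-1,2-dioxolane-3,5-diol
Product: 3 3,5-dimethoxy-3,5-dimethyl-1,2-dioxolane (cis/trans mixture)
Conditions: MeOH, CSA (5 mol %), 3 Å MS, 0 °C → rt
Reagents that add atoms: methanol, CO
Why: Acid-catalysed peroxyhemiketal → peroxyketal exchange (the SN1-type etherification used to make 3-alkoxy-1,2-dioxolanes) turns both OH groups into methoxy leaving groups.

Step 3
Reactants: 4 3-chloro-2-(chloromethyl)prop-1-ene
Product: 5 trimethyl{2-[(trimethylsilyl)methyl]prop-2-en-1-yl}silane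
Conditions: Mg, Me3SiCl, THF, reflux
Reagents that add atoms: chlorotrimethylsilane, C[Si](C)(C)Cl
Why: In-situ Grignard (Barbier) double silylation of the bis-allylic chloride, the standard preparation of this conjunctive 1,3-bis-nucleophile.

Step 4
Reactants: 3 3,5-dimethoxy-3,5-dimethyl-1,2-dioxolane; 5 trimethyl{2-[(trimethylsilyl)methyl]prop-2-en-1-yl}silane
Product: 7 (1R,5S)-1,5-dimethyl-3-methylidene-6,7-dioxabicyclo[3.2.1]octane (meso, bridgehead methyls cis), via 3-methoxy-3,5-dimethyl-5-{2-[(trimethylsilyl)methyl]prop-2-en-1-yl}-1,2-dioxolane 6 (not isolated)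
Conditions: TMSOTf (0.3 equiv), CH2Cl2 (0.02 M), −78 → −30 °C; Et3N quench
Reagents that add atoms: none
Why: Proposed new method: TMSOTf ionises one peroxyketal C–OMe of 3 to a peroxycarbenium ion that is captured by the allylsilane (SE2′, loss of Me3Si) to give 6, whose second C–OMe then ionises and is trapped by the remaining allylsilane arm in a six-membered ring closure; the three-carbon bridge can only span one face of the dioxolane, so the two methyl groups are forced cis and the product is meso whatever the composition of 3; the closest known reactions are the Lewis-acid allylation of 3-alkoxy-1,2-dioxolanes through peroxycarbenium ions and the annulation of this bis-silane with cyclic bis-acetals such as 2,5-dimethoxytetrahydrofuran to give 8-oxabicyclo[3.2.1]octanes.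

Step 5
Reactants: 7 (1R,5S)-1,5-dimethyl-3-methylidene-6,7-dioxabicyclo[3.2.1]octane
Product: 8 (1R,5S)-1,5-dimethyl-6,7-dioxabicyclo[3.2.1]octan-3-one (meso)
Conditions: O3, CH2Cl2/MeOH, −78 °C; Me2S, → rt
Reagents that add atoms: ozone, [O-][O+]=O
Why: Ozonolysis of the exocyclic 1,1-disubstituted alkene with reductive work-up; the tetrasubstituted dialkyl peroxide has no α-H and is inert to ozone and Me2S, and the product is still meso.

Step 6
Reactants: 8 (1R,5S)-1,5-dimethyl-6,7-dioxabicyclo[3.2.1]octan-3-one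
Product: 9 (1S,6R)-1,6-dimethyl-3,7,8-trioxabicyclo[4.2.1]nonan-4-one
Conditions: recombinant cyclohexanone monooxygenase (BVMO), NADP+ (cat.), alcohol dehydrogenase/iPrOH (NADPH recycling), air, Tris buffer pH 8, 25 °C
Reagents that add atoms: dioxygen, O=O
Why: Enzymatic Baeyer–Villiger desymmetrisation of a meso cyclohexanone: the flavin hydroperoxide adds to the carbonyl and only one of the two enantiotopic α-CH2 groups migrates, which fixes the absolute configuration of both quaternary peroxide carbons at once (the future 3R,5R) without any enol or enolate, so the β-peroxy ketone cannot open by retro-Michael.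

Step 7
Reactants: 9 (1S,6R)-1,6-dimethyl-3,7,8-trioxabicyclo[4.2.1]nonan-4-one
Product: 10 2-[(3R,5S)-5-(hydroxymethyl)-3,5-dimethyl-1,2-dioxolan-3-yl]acetic acid
Conditions: LiOH·H2O (2 equiv), THF/H2O, 0 °C; 1 M HCl to pH 3
Reagents that add atoms: lithium hydroxide, [Li+].[OH-]
Why: Lactone saponification by acyl–oxygen cleavage leaves both stereocentres untouched; LiOH hydrolysis of β-peroxy esters is routine and the carboxylate formed does not lose the peroxide by E1cB.

Step 8
Reactants: 10 2-[(3R,5S)-5-(hydroxymethyl)-3,5-dimethyl-1,2-dioxolan-3-yl]acetic acid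
Product: 11 2-[(3R,5S)-5-formyl-3,5-dimethyl-1,2-dioxolan-3-yl]acetic acid
Conditions: Dess–Martin periodinane (1.3 equiv), CH2Cl2, 0 °C → rt
Reagents that add atoms: none
Why: Dess–Martin oxidation of the neopentyl primary alcohol under non-basic conditions; the α-peroxy aldehyde has a quaternary α-carbon, so it can neither epimerise nor undergo Kornblum–DeLaMare cleavage.

Step 9
Reactants: 12 1,8-dibromooctane; 13 1-phenyl-1H-tetrazole-5-thiol
Product: 14 5-[(8-bromooctyl)sulfanyl]-1-phenyl-1H-tetrazole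
Conditions: 12 (3 equiv), K2CO3, acetone, rt
Reagents that add atoms: none
Why: SN2 S-alkylation of the acidic tetrazole thiol; excess dibromide suppresses double substitution.

Step 10
Reactants: 14 5-[(8-bromooctyl)sulfanyl]-1-phenyl-1H-tetrazole
Product: 15 triphenyl{8-[(1-phenyl-1H-tetrazol-5-yl)sulfanyl]octyl}phosphonium bromide
Conditions: PPh3 (1.1 equiv), MeCN, reflux
Reagents that add atoms: triphenylphosphine, c1ccccc1P(c1ccccc1)c1ccccc1
Why: SN2 quaternisation of triphenylphosphine by the primary bromide; the heteroaryl thioether is inert.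

Step 11
Reactants: 11 2-[(3R,5S)-5-formyl-3,5-dimethyl-1,2-dioxolan-3-yl]acetic acid; 15 triphenyl{8-[(1-phenyl-1H-tetrazol-5-yl)sulfanyl]octyl}phosphonium bromide
Product: 17 2-[(3R,5S)-3,5-dimethyl-5-{(1Z)-9-[(1-phenyl-1H-tetrazol-5-yl)sulfanyl]non-1-en-1-yl}-1,2-dioxolan-3-yl]acetic acid, via triphenyl{8-[(1-phenyl-1H-tetrazol-5-yl)sulfanyl]octylidene}-λ5-phosphane 16 (not isolated)
Conditions: 15, NaHMDS, THF, −78 °C; then 11 (pre-treated with NaH, 1.0 equiv, THF, 0 °C), −78 → 0 °C; 1 M HCl work-up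
Reagents that add atoms: none
Why: Wittig olefination with a non-stabilised ylide (Z-selective, though the geometry is irrelevant because the alkene is reduced next); the acid is carried as its sodium carboxylate, which resists enolisation and retro-peroxy-Michael opening, and olefination of α-peroxy aldehydes with phosphoranes is known.

Step 12
Reactants: 17 2-[(3R,5S)-3,5-dimethyl-5-{(1Z)-9-[(1-phenyl-1H-tetrazol-5-yl)sulfanyl]non-1-en-1-yl}-1,2-dioxolan-3-yl]acetic acid
Product: 18 2-[(3R,5R)-3,5-dimethyl-5-{9-[(1-phenyl-1H-tetrazol-5-yl)sulfanyl]nonyl}-1,2-dioxolan-3-yl]acetic acid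
Conditions: dipotassium azodicarboxylate (10 equiv, portionwise), AcOH, MeOH/CH2Cl2, 0 °C → rt
Reagents that add atoms: none
Why: Diimide reduction (concerted syn transfer of H2 to the disubstituted alkene) is the classical way to saturate a C=C next to an O–O bond, which metal-catalysed hydrogenation would cleave; thioether, tetrazole and acid are untouched.

Step 13
Reactants: 18 2-[(3R,5R)-3,5-dimethyl-5-{9-[(1-phenyl-1H-tetrazol-5-yl)sulfanyl]nonyl}-1,2-dioxolan-3-yl]acetic acid
Product: 19 2-[(3R,5R)-3,5-dimethyl-5-{9-[(1-phenyl-1H-tetrazol-5-yl)sulfonyl]nonyl}-1,2-dioxolan-3-yl]acetic acid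
Conditions: (NH4)6Mo7O24·4H2O (10 mol %), 30% H2O2 (6 equiv), EtOH, 0 °C → rt
Reagents that add atoms: hydrogen peroxide, OO
Why: Mo(VI)/H2O2 oxidation of the tetrazolyl sulfide to the sulfone (standard preparation of Julia–Kocienski reagents); no alkene remains to be epoxidised and the hindered dialkyl peroxide is inert.

Step 14
Reactants: 19 2-[(3R,5R)-3,5-dimethyl-5-{9-[(1-phenyl-1H-tetrazol-5-yl)sulfonyl]nonyl}-1,2-dioxolan-3-yl]acetic acid; 20 (2E,4E)-hepta-2,4-dienal
Product: 21 2-[(3R,5R)-5-[(9E,11E,13E)-hexadeca-9,11,13-trien-1-yl]-3,5-dimethyl-1,2-dioxolan-3-yl]acetic acid (CID9842769)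
Conditions: KHMDS (2.2 equiv), DME, −60 °C; 20 (1.3 equiv), −60 °C → rt; 1 M HCl to pH 3–4, BHT, dark
Reagents that add atoms: none
Why: Julia–Kocienski olefination (addition, Smiles rearrangement, loss of SO2 and tetrazolate): the PT-sulfone/KHMDS/DME combination forms the new C9=C10 bond E-selectively, the 11E,13E geometry arrives intact with the dienal, and the dianion (carboxylate plus sulfonyl carbanion) leaves the peroxide and both quaternary centres untouched.

## Compound list

1 | pentane-2,4-dione | CC(=O)CC(C)=O | starting material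
2 | 3,5-dimethyl-1,2-dioxolane-3,5-diol (cis/trans mixture) | CC1(O)CC(C)(O)OO1 | intermediate
3 | 3,5-dimethoxy-3,5-dimethyl-1,2-dioxolane (cis/trans mixture) | COC1(C)CC(C)(OC)OO1 | intermediate
4 | 3-chloro-2-(chloromethyl)prop-1-ene | C=C(CCl)CCl | starting material
5 | trimethyl{2-[(trimethylsilyl)methyl]prop-2-en-1-yl}silane | C=C(C[Si](C)(C)C)C[Si](C)(C)C | intermediate
6 | 3-methoxy-3,5-dimethyl-5-{2-[(trimethylsilyl)methyl]prop-2-en-1-yl}-1,2-dioxolane (diastereomer mixture, not isolated) | COC1(C)CC(C)(CC(=C)C[Si](C)(C)C)OO1 | intermediate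
7 | (1R,5S)-1,5-dimethyl-3-methylidene-6,7-dioxabicyclo[3.2.1]octane (meso) | C=C1C[C@]2(C)C[C@](C)(C1)OO2 | intermediate
8 | (1R,5S)-1,5-dimethyl-6,7-dioxabicyclo[3.2.1]octan-3-one (meso) | O=C1C[C@]2(C)C[C@](C)(C1)OO2 | intermediate
9 | (1S,6R)-1,6-dimethyl-3,7,8-trioxabicyclo[4.2.1]nonan-4-one | O=C1OC[C@]2(C)C[C@](C)(C1)OO2 | intermediate
10 | 2-[(3R,5S)-5-(hydroxymethyl)-3,5-dimethyl-1,2-dioxolan-3-yl]acetic acid | OC[C@]1(C)C[C@](C)(CC(=O)O)OO1 | intermediate
11 | 2-[(3R,5S)-5-formyl-3,5-dimethyl-1,2-dioxolan-3-yl]acetic acid | O=C[C@]1(C)C[C@](C)(CC(=O)O)OO1 | intermediate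
12 | 1,8-dibromooctane | BrCCCCCCCCBr | starting material
13 | 1-phenyl-1H-tetrazole-5-thiol | SC1=NN=NN1c1ccccc1 | starting material
14 | 5-[(8-bromooctyl)sulfanyl]-1-phenyl-1H-tetrazole | BrCCCCCCCCSC1=NN=NN1c1ccccc1 | intermediate
15 | triphenyl{8-[(1-phenyl-1H-tetrazol-5-yl)sulfanyl]octyl}phosphonium bromide | [Br-].c1ccccc1[P+](c1ccccc1)(c1ccccc1)CCCCCCCCSC1=NN=NN1c1ccccc1 | intermediate
16 | triphenyl{8-[(1-phenyl-1H-tetrazol-5-yl)sulfanyl]octylidene}-λ5-phosphane (ylide, not isolated) | c1ccccc1P(c1ccccc1)(c1ccccc1)=CCCCCCCCSC1=NN=NN1c1ccccc1 | intermediate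
17 | 2-[(3R,5S)-3,5-dimethyl-5-{(1Z)-9-[(1-phenyl-1H-tetrazol-5-yl)sulfanyl]non-1-en-1-yl}-1,2-dioxolan-3-yl]acetic acid | c1ccccc1N1N=NN=C1SCCCCCCC/C=C\[C@]1(C)C[C@](C)(CC(=O)O)OO1 | intermediate
18 | 2-[(3R,5R)-3,5-dimethyl-5-{9-[(1-phenyl-1H-tetrazol-5-yl)sulfanyl]nonyl}-1,2-dioxolan-3-yl]acetic acid | c1ccccc1N1N=NN=C1SCCCCCCCCC[C@]1(C)C[C@](C)(CC(=O)O)OO1 | intermediate
19 | 2-[(3R,5R)-3,5-dimethyl-5-{9-[(1-phenyl-1H-tetrazol-5-yl)sulfonyl]nonyl}-1,2-dioxolan-3-yl]acetic acid | c1ccccc1N1N=NN=C1S(=O)(=O)CCCCCCCCC[C@]1(C)C[C@](C)(CC(=O)O)OO1 | intermediate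
20 | (2E,4E)-hepta-2,4-dienal | CC/C=C/C=C/C=O | starting material
21 | 2-[(3R,5R)-5-[(9E,11E,13E)-hexadeca-9,11,13-trien-1-yl]-3,5-dimethyl-1,2-dioxolan-3-yl]acetic acid | CC/C=C/C=C/C=C/CCCCCCCC[C@]1(C)C[C@](C)(CC(=O)O)OO1 | target

## Step count and risks

Total steps: 14. Longest linear sequence: 11 steps (1, 2, 4, 5, 6, 7, 8, 11, 12, 13, 14) from pentane-2,4-dione.

Most likely to fail, first: step 4. The bis-peroxyketal may undergo Criegee/Hock-type fragmentation under the Lewis acid, or be allylated twice intermolecularly, before the ring closes. The fallback sets out from 3 and changes the bis-nucleophile and the ring-forming bond type. Compound 3 is treated (TMSOTf, CH2Cl2, −78 °C) with commercial 1-methoxy-1,3-bis(trimethylsilyloxy)buta-1,3-diene (COC(O[Si](C)(C)C)=CC(=C)O[Si](C)(C)C), a much stronger π-nucleophile than the allylsilane. The first Mukaiyama-type attack gives methyl 4-(5-methoxy-3,5-dimethyl-1,2-dioxolan-3-yl)-3-[(trimethylsilyl)oxy]but-2-enoate F1 (not isolated), which closes onto the second peroxyketal carbon to give racemic methyl 1,5-dimethyl-3-oxo-6,7-dioxabicyclo[3.2.1]octane-2-carboxylate F2. Pig-liver esterase at pH 7 then gives 1,5-dimethyl-3-oxo-6,7-dioxabicyclo[3.2.1]octane-2-carboxylic acid F3, which loses CO2 at 25–35 °C and comes back to the route at ketone 8.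

Second: step 6. The enzyme may not accept a ketone flanked by two quaternary bridgeheads, or may give low ee. The fallback sets out from 8 and replaces desymmetrisation by classical resolution. mCPBA/NaHCO3 in CH2Cl2 gives racemic 1,6-dimethyl-3,7,8-trioxabicyclo[4.2.1]nonan-4-one F4, and LiOH gives racemic 2-[5-(hydroxymethyl)-3,5-dimethyl-1,2-dioxolan-3-yl]acetic acid F5. The less soluble diastereomeric salt with one enantiomer of 1-phenylethan-1-amine (the one that precipitates the 3R,5S acid, fixed in a first screen), 1-phenylethan-1-aminium 2-[(3R,5S)-5-(hydroxymethyl)-3,5-dimethyl-1,2-dioxolan-3-yl]acetate F6, is crystallised, and acidification comes back to the route at 10.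

Third: step 2. Acidic methanol may send the bis(peroxyhemiketal) back to diketone and H2O2 or to open-chain hydroperoxy ketals. The fallback sets out from 2 and avoids acid-catalysed ketal exchange altogether. Neutral O-silylation (Me3SiCl, imidazole, CH2Cl2, 0 °C) gives 3,5-dimethyl-3,5-bis[(trimethylsilyl)oxy]-1,2-dioxolane F7. F7 is taken directly into the annulation with 5 (TMSOTf, CH2Cl2, −78 °C), passing through 3,5-dimethyl-3-[(trimethylsilyl)oxy]-5-{2-[(trimethylsilyl)methyl]prop-2-en-1-yl}-1,2-dioxolane F8 (not isolated), and comes back to the route at 7.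

Further compounds

F1 | step 4 | methyl 4-(5-methoxy-3,5-dimethyl-1,2-dioxolan-3-yl)-3-[(trimethylsilyl)oxy]but-2-enoate (isomer mixture, not isolated) | COC(=O)C=C(O[Si](C)(C)C)CC1(C)CC(C)(OC)OO1
F2 | step 4 | racemic methyl 1,5-dimethyl-3-oxo-6,7-dioxabicyclo[3.2.1]octane-2-carboxylate (C2 epimers) | O=C1C(C(=O)OC)[C@]2(C)C[C@](C)(C1)OO2.O=C1C(C(=O)OC)[C@@]2(C)C[C@@](C)(C1)OO2
F3 | step 4 | racemic 1,5-dimethyl-3-oxo-6,7-dioxabicyclo[3.2.1]octane-2-carboxylic acid (not isolated) | O=C1C(C(=O)O)[C@]2(C)C[C@](C)(C1)OO2.O=C1C(C(=O)O)[C@@]2(C)C[C@@](C)(C1)OO2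
F4 | step 6 | racemic 1,6-dimethyl-3,7,8-trioxabicyclo[4.2.1]nonan-4-one | O=C1OC[C@]2(C)C[C@](C)(C1)OO2.O=C1OC[C@@]2(C)C[C@@](C)(C1)OO2
F5 | step 6 | racemic 2-[5-(hydroxymethyl)-3,5-dimethyl-1,2-dioxolan-3-yl]acetic acid (methyls cis) | OC[C@]1(C)C[C@](C)(CC(=O)O)OO1.OC[C@@]1(C)C[C@@](C)(CC(=O)O)OO1
F6 | step 6 | 1-phenylethan-1-aminium 2-[(3R,5S)-5-(hydroxymethyl)-3,5-dimethyl-1,2-dioxolan-3-yl]acetate (the structure does not show the hand of the amine) | CC([NH3+])c1ccccc1.OC[C@]1(C)C[C@](C)(CC(=O)[O-])OO1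
F7 | step 2 | 3,5-dimethyl-3,5-bis[(trimethylsilyl)oxy]-1,2-dioxolane (cis/trans mixture) | C[Si](C)(C)OC1(C)CC(C)(O[Si](C)(C)C)OO1
F8 | step 2 | 3,5-dimethyl-3-[(trimethylsilyl)oxy]-5-{2-[(trimethylsilyl)methyl]prop-2-en-1-yl}-1,2-dioxolane (not isolated) | C[Si](C)(C)OC1(C)CC(C)(CC(=C)C[Si](C)(C)C)OO1
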